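**Retrosynthetic overview**
1. C17–OAc, C7=C8 and C9–H: acetate ⇐ SeO2 hydroxylation of the C17 methyl ⇐ reductive 1,3-transposition of a C7 allylic alcohol ⇐ 7-oxo-8-ene ester.
2. C9–C11: Negishi coupling of a ring B enol triflate with the alkylzinc made from methyl hydrogen (R)-3-methylglutarate, which brings C11–C16 and the C13 center.
3. Ring A: the C3–C4 bond is closed by a hydrogen-atom-transfer radical cyclisation of a C5 2-propenyl group onto a C3 tosylhydrazone carried by C10, with traceless loss of sulfinate and N2.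
4. Enabling feature: C4 of ring A is a quaternary carbon with two methyls next to ring-fusion C5, and C3 is a bare CH2. A 2-propenyl group on C5 of ring B is therefore a latent tertiary C4 radical whose =CH2 becomes the second methyl, and the trans C5/C10 arms on ring B can only close to a trans-decalin.
5. Ring order: ring B is (S)-carvone (C5 center, C17 methyl, C7–C9 functionality; C10 set by methylation, then propargylation), then ring A is formed in the key step.

Key step: step 5

Assumption: the target is read as an ent-labdane (5R,9S,10R,13R; labdane numbering is used for all locants), so (S)-(+)-carvone and methyl hydrogen (R)-3-methylglutarate are the matching commercial enantiomers.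

**Step 1**
Reactants: 1 (S)-(+)-carvone
Product: 3 6-methylcarvone [(5S)-2,6-dimethyl-5-(prop-1-en-2-yl)cyclohex-2-en-1-one; C6 epimer mixture], via lithium dienolate 2 (not isolated)
Conditions: LiN(i-Pr)2, THF, −78 °C; then MeI, −78 → 0 °C
Reagents that add atoms: iodomethane, CI
Why: Kinetic deprotonation takes the alpha-prime CH2 (future C10) and the cross-conjugated dienolate 2 is C-methylated (kinetic enolate alkylation), giving the new center as an epimer mixture that is planarised again in step 2.

**Step 2**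
Reactants: 3 6-methylcarvone
Product: 5 (5R,6R)-2,6-dimethyl-5-(prop-1-en-2-yl)-6-(prop-2-yn-1-yl)cyclohex-2-en-1-one, via lithium enolate 4 (not isolated)
Conditions: LiN(i-Pr)2, THF, −78 °C; then propargyl bromide, −78 → 23 °C
Reagents that add atoms: 3-bromoprop-1-yne, C#CCBr
Why: In this second kinetic enolate alkylation the tetrasubstituted enolate 4 should take the propargylic bromide on the face anti to the adjacent 2-propenyl group, which sets quaternary C10 with the three-carbon arm trans and the methyl cis to the future C4 unit.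

**Step 3**
Reactants: 5 the propargyl ketone
Product: 6 3-[(1R,6R)-1,3-dimethyl-2-oxo-6-(prop-1-en-2-yl)cyclohex-3-en-1-yl]propanal
Conditions: [CpRu(MeCN)3]PF6 (5 mol %), 5,5'-bis(trifluoromethyl)-2,2'-bipyridine (5 mol %), NMP/H2O 4:1, 25 °C
Reagents that add atoms: water, O
Why: Ruthenium-vinylidene catalysed anti-Markovnikov hydration of the terminal alkyne should deliver the aldehyde under neutral conditions that leave the enone and the 1,1-disubstituted alkene alone, and no stereocenter is formed.

**Step 4**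
Reactants: 6 the aldehyde
Product: 7 N'-[(1E)-3-[(1R,6R)-1,3-dimethyl-2-oxo-6-(prop-1-en-2-yl)cyclohex-3-en-1-yl]propylidene]-4-methylbenzenesulfonohydrazide
Conditions: TsNHNH2, MeOH, 23 °C
Reagents that add atoms: 4-methylbenzenesulfonohydrazide, Cc1ccc(cc1)S(=O)(=O)NN
Why: Hydrazone condensation should occur only at the unhindered aldehyde because the conjugated ketone is flanked by the quaternary carbon, and it creates no stereocenter.

**Step 5**
Reactants: 7 the tosylhydrazone
Product: 10 (4aR,8aR)-2,5,5,8a-tetramethyl-4a,5,6,7,8,8a-hexahydronaphthalen-1(4H)-one, via cyclised tosylhydrazine 8 (not isolated), via alkyl diazene 9 (not isolated)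
Conditions: Fe(acac)3 (30 mol %), PhSiH3 (2.5 equiv), EtOH/THF, 60 °C; then NaOAc, MeOH, 65 °C
Reagents that add atoms: none
Why: An iron hydride formed from Fe(acac)3 and PhSiH3 transfers a hydrogen atom to the CH2 terminus of the 2-propenyl group, the tertiary C4 radical adds to the hydrazone carbon C3, the hydrazinyl radical is reduced and protonated to 8, and acetate then expels toluenesulfinate to give diazene 9, which loses N2 and leaves C3 as CH2. The closest known reaction types are the hydrogen-atom-transfer coupling of unactivated alkenes with sulfonylhydrazones (olefin hydromethylation with formaldehyde sulfonylhydrazones, and intramolecular alkene–hydrazone cyclisations) together with the sulfinate/N2 loss of N-alkyl-N'-sulfonylhydrazines. Ring A closes in the 6-exo-trig mode onto the C=N carbon, which avoids the 5-exo versus 6-endo ambiguity of an all-carbon acceptor. The only new stereocenter, C3 of 8, is transient and disappears on denitrogenation; C4 is not stereogenic, and the trans ring fusion follows from the existing C5 and C10 centers because the trans-disposed arms can only bridge diequatorially. The step needs chemoselective hydrogen-atom transfer to the 1,1-disubstituted alkene in the presence of the trisubstituted enone; this is secured by the higher reactivity of the electron-rich terminal alkene, by the polarity match between the nucleophilic tertiary radical and the electrophilic hydrazone carbon, and by the absence of any other ring closure within reach of the radical.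

**Step 6**
Reactants: 10 the bicyclic enone
Product: 12 (4aR,8aR)-2,5,5,8a-tetramethyl-3,4,4a,5,6,7,8,8a-octahydronaphthalen-1-yl trifluoromethanesulfonate, via lithium enolate 11 (not isolated)
Conditions: Li[HB(s-Bu)3], THF, −78 °C; then PhNTf2, −78 → 0 °C
Reagents that add atoms: N-phenylbis(trifluoromethanesulfonimide), O=S(=O)(N(c1ccccc1)S(=O)(=O)C(F)(F)F)C(F)(F)F
Why: The bulky borohydride should add 1,4 to this beta-unsubstituted enone whose carbonyl is shielded by quaternary C10 (conjugate reduction), and the regiodefined enolate 11 is O-sulfonylated (enolate triflation) without creating a stereocenter.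

**Step 7**
Reactants: 13 methyl hydrogen (R)-3-methylglutarate
Product: 14 methyl (3R)-5-hydroxy-3-methylpentanoate
Conditions: BH3·SMe2, THF, 0 → 23 °C; MeOH quench
Reagents that add atoms: none
Why: Chemoselective borane reduction takes the carboxylic acid much faster than the methyl ester, and the chiral-pool center (future C13) is not touched.

**Step 8**
Reactants: 14 the hydroxy ester
Product: 15 methyl (3S)-5-iodo-3-methylpentanoate
Conditions: I2, PPh3, imidazole, CH2Cl2, 0 °C
Reagents that add atoms: iodine, II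
Why: Appel-type iodination of the primary alcohol by SN2 displacement of the oxyphosphonium ion is fast at 0 °C and should outrun lactonisation, with the remote stereocenter unaffected (the descriptor changes only through priorities).

**Step 9**
Reactants: 12 the enol triflate; 15 the iodo ester
Product: 17 methyl (3R)-3-methyl-5-[(4aR,8aR)-2,5,5,8a-tetramethyl-3,4,4a,5,6,7,8,8a-octahydronaphthalen-1-yl]pentanoate, via alkylzinc iodide 16 (not isolated)
Conditions: 15, Zn dust (activated), LiCl, THF, 40 °C; then 12, Pd(dppf)Cl2 (5 mol %), THF/DMA, 60 °C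
Reagents that add atoms: none
Why: Zinc inserts into the primary C–I bond without touching the ester and alkylzinc 16 should undergo Negishi sp3–sp2 cross-coupling with the hindered enol triflate (the coupling type established for 2,6,6-trimethylcyclohexenyl triflates, with dppf suppressing beta-hydride elimination), joining C11 to C9 without creating a stereocenter.

**Step 10**
Reactants: 17 the 8-ene ester
Product: 19 methyl (3R)-3-methyl-5-[(4aR,8aR)-2,5,5,8a-tetramethyl-3-oxo-3,4,4a,5,6,7,8,8a-octahydronaphthalen-1-yl]pentanoate, via allylic tert-butyl peroxide 18 (not isolated)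
Conditions: Rh2(cap)4 (1 mol %), t-BuOOH (70% aq.), K2CO3 (cat.), CH2Cl2, 23 °C
Reagents that add atoms: tert-butyl hydroperoxide, CC(C)(C)OO
Why: This dirhodium caprolactamate/t-BuOOH allylic C–H oxidation should abstract the stereoelectronically aligned ring C7–H and collapse peroxide 18 to the conjugated enone, C7 being favoured over C11 (next to quaternary C10) and over the C17 methyl, with no stereocenter formed.

**Step 11**
Reactants: 19 the enone ester
Product: 20 methyl (3R)-5-[(3R,4aR,8aR)-3-hydroxy-2,5,5,8a-tetramethyl-3,4,4a,5,6,7,8,8a-octahydronaphthalen-1-yl]-3-methylpentanoate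
Conditions: NaBH4, CeCl3·7H2O, MeOH, −20 °C
Reagents that add atoms: none
Why: Luche 1,2-reduction should deliver hydride along the axial trajectory of the half-chair enone, so the C7 hydroxyl ends pseudo-equatorial and cis to the C10 methyl (substrate control), while the ester is untouched.

**Step 12**
Reactants: 20 the allylic alcohol
Product: 23 methyl (3R)-3-methyl-5-[(1R,4aR,8aR)-2,5,5,8a-tetramethyl-1,4,4a,5,6,7,8,8a-octahydronaphthalen-1-yl]pentanoate, via allylic sulfonylhydrazine 21 (not isolated), via allylic diazene 22 (not isolated)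
Conditions: 2-nitrobenzenesulfonyl hydrazide, PPh3, DEAD, THF, −30 → 23 °C
Reagents that add atoms: none
Why: In this reductive 1,3-transposition the Mitsunobu displacement inverts C7, loss of sulfinate gives allylic diazene 22, and its retro-ene loss of N2 delivers hydrogen suprafacially to C9 on the face anti to the C10 methyl while the alkene moves to C7=C8, which sets C9 with the side chain equatorial.

**Step 13**
Reactants: 23 the 7-ene ester
Product: 24 methyl (3R)-5-[(1S,4aR,8aR)-2-(hydroxymethyl)-5,5,8a-trimethyl-1,4,4a,5,6,7,8,8a-octahydronaphthalen-1-yl]-3-methylpentanoate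
Conditions: SeO2 (0.5 equiv), t-BuOOH, CH2Cl2, 23 °C
Reagents that add atoms: tert-butyl hydroperoxide, CC(C)(C)OO (terminal oxidant; the oxygen is passed on by catalytic selenium dioxide, O=[Se]=O)
Why: Selenium dioxide allylic hydroxylation (ene reaction, then [2,3]-sigmatropic shift) attacks alpha to the more substituted alkene carbon C8 and should prefer the C17 methyl over the hindered tertiary C9–H, so the alkene stays at C7=C8 and no stereocenter is created or disturbed.

**Step 14**
Reactants: 24 the allylic alcohol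
Product: 25 methyl (3R)-5-[(1S,4aR,8aR)-2-(acetoxymethyl)-5,5,8a-trimethyl-1,4,4a,5,6,7,8,8a-octahydronaphthalen-1-yl]-3-methylpentanoate (target)
Conditions: Ac2O, pyridine, DMAP (cat.), CH2Cl2, 23 °C
Reagents that add atoms: acetic anhydride, CC(=O)OC(C)=O
Why: DMAP-catalysed acylation of the unhindered primary allylic alcohol is straightforward and touches no stereocenter.

**Compound list**
1 | (S)-(+)-carvone, (5S)-2-methyl-5-(prop-1-en-2-yl)cyclohex-2-en-1-one | O=C1C(C)=CC[C@H](C(C)=C)C1 | starting material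
2 | lithium (3S)-6-methyl-3-(prop-1-en-2-yl)cyclohexa-1,5-dien-1-olate (dienolate of 1, not isolated) | [Li]OC1=C[C@@H](C(C)=C)CC=C1C | intermediate
3 | 6-methylcarvone, (5S)-2,6-dimethyl-5-(prop-1-en-2-yl)cyclohex-2-en-1-one (C6 epimer mixture; major trans (5S,6R) isomer drawn) | O=C1C(C)=CC[C@H](C(C)=C)[C@H]1C | intermediate
4 | lithium (3R)-2,6-dimethyl-3-(prop-1-en-2-yl)cyclohexa-1,5-dien-1-olate (enolate of 3, not isolated) | [Li]OC1=C(C)[C@@H](C(C)=C)CC=C1C | intermediate
5 | (5R,6R)-2,6-dimethyl-5-(prop-1-en-2-yl)-6-(prop-2-yn-1-yl)cyclohex-2-en-1-one | O=C1C(C)=CC[C@H](C(C)=C)[C@@]1(C)CC#C | intermediate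
6 | 3-[(1R,6R)-1,3-dimethyl-2-oxo-6-(prop-1-en-2-yl)cyclohex-3-en-1-yl]propanal | O=C1C(C)=CC[C@H](C(C)=C)[C@@]1(C)CCC=O | intermediate
7 | N'-[(1E)-3-[(1R,6R)-1,3-dimethyl-2-oxo-6-(prop-1-en-2-yl)cyclohex-3-en-1-yl]propylidene]-4-methylbenzenesulfonohydrazide | O=C1C(C)=CC[C@H](C(C)=C)[C@@]1(C)CC/C=N/NS(=O)(=O)c1ccc(C)cc1 | intermediate
8 | (4aR,8aR)-2,5,5,8a-tetramethyl-6-[2-(4-methylbenzenesulfonyl)hydrazinyl]-4a,5,6,7,8,8a-hexahydronaphthalen-1(4H)-one (C6 epimers, not isolated) | O=C1C(C)=CC[C@@H]2C(C)(C)C(NNS(=O)(=O)c3ccc(C)cc3)CC[C@@]12C | intermediate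
9 | (4aR,8aR)-6-diazenyl-2,5,5,8a-tetramethyl-4a,5,6,7,8,8a-hexahydronaphthalen-1(4H)-one (C6 epimers, not isolated) | O=C1C(C)=CC[C@@H]2C(C)(C)C(N=N)CC[C@@]12C | intermediate
10 | (4aR,8aR)-2,5,5,8a-tetramethyl-4a,5,6,7,8,8a-hexahydronaphthalen-1(4H)-one | O=C1C(C)=CC[C@@H]2C(C)(C)CCC[C@@]12C | intermediate
11 | lithium (4aR,8aR)-2,5,5,8a-tetramethyl-3,4,4a,5,6,7,8,8a-octahydronaphthalen-1-olate (not isolated) | [Li]OC1=C(C)CC[C@@H]2C(C)(C)CCC[C@@]12C | intermediate
12 | (4aR,8aR)-2,5,5,8a-tetramethyl-3,4,4a,5,6,7,8,8a-octahydronaphthalen-1-yl trifluoromethanesulfonate | FC(F)(F)S(=O)(=O)OC1=C(C)CC[C@@H]2C(C)(C)CCC[C@@]12C | intermediate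
13 | methyl hydrogen (R)-3-methylglutarate, (3R)-5-methoxy-3-methyl-5-oxopentanoic acid | COC(=O)C[C@H](C)CC(=O)O | starting material
14 | methyl (3R)-5-hydroxy-3-methylpentanoate | COC(=O)C[C@H](C)CCO | intermediate
15 | methyl (3S)-5-iodo-3-methylpentanoate | COC(=O)C[C@H](C)CCI | intermediate
16 | [(3S)-5-methoxy-3-methyl-5-oxopentyl]zinc iodide (not isolated) | COC(=O)C[C@H](C)CC[Zn]I | intermediate
17 | methyl (3R)-3-methyl-5-[(4aR,8aR)-2,5,5,8a-tetramethyl-3,4,4a,5,6,7,8,8a-octahydronaphthalen-1-yl]pentanoate | COC(=O)C[C@H](C)CCC1=C(C)CC[C@@H]2C(C)(C)CCC[C@@]12C | intermediate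
18 | methyl (3R)-5-[(4aR,8aR)-3-(tert-butylperoxy)-2,5,5,8a-tetramethyl-3,4,4a,5,6,7,8,8a-octahydronaphthalen-1-yl]-3-methylpentanoate (C3 epimers, not isolated) | COC(=O)C[C@H](C)CCC1=C(C)C(OOC(C)(C)C)C[C@@H]2C(C)(C)CCC[C@@]12C | intermediate
19 | methyl (3R)-3-methyl-5-[(4aR,8aR)-2,5,5,8a-tetramethyl-3-oxo-3,4,4a,5,6,7,8,8a-octahydronaphthalen-1-yl]pentanoate | COC(=O)C[C@H](C)CCC1=C(C)C(=O)C[C@@H]2C(C)(C)CCC[C@@]12C | intermediate
20 | methyl (3R)-5-[(3R,4aR,8aR)-3-hydroxy-2,5,5,8a-tetramethyl-3,4,4a,5,6,7,8,8a-octahydronaphthalen-1-yl]-3-methylpentanoate | COC(=O)C[C@H](C)CCC1=C(C)[C@H](O)C[C@@H]2C(C)(C)CCC[C@@]12C | intermediate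
21 | methyl (3R)-3-methyl-5-[(3S,4aR,8aR)-2,5,5,8a-tetramethyl-3-[1-(2-nitrobenzenesulfonyl)hydrazinyl]-3,4,4a,5,6,7,8,8a-octahydronaphthalen-1-yl]pentanoate (not isolated) | COC(=O)C[C@H](C)CCC1=C(C)[C@@H](N(N)S(=O)(=O)c3ccccc3[N+](=O)[O-])C[C@@H]2C(C)(C)CCC[C@@]12C | intermediate
22 | methyl (3R)-5-[(3S,4aR,8aR)-3-diazenyl-2,5,5,8a-tetramethyl-3,4,4a,5,6,7,8,8a-octahydronaphthalen-1-yl]-3-methylpentanoate (not isolated) | COC(=O)C[C@H](C)CCC1=C(C)[C@@H](N=N)C[C@@H]2C(C)(C)CCC[C@@]12C | intermediate
23 | methyl (3R)-3-methyl-5-[(1R,4aR,8aR)-2,5,5,8a-tetramethyl-1,4,4a,5,6,7,8,8a-octahydronaphthalen-1-yl]pentanoate | COC(=O)C[C@H](C)CC[C@@H]1C(C)=CC[C@@H]2C(C)(C)CCC[C@@]12C | intermediate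
24 | methyl (3R)-5-[(1S,4aR,8aR)-2-(hydroxymethyl)-5,5,8a-trimethyl-1,4,4a,5,6,7,8,8a-octahydronaphthalen-1-yl]-3-methylpentanoate | COC(=O)C[C@H](C)CC[C@@H]1C(CO)=CC[C@@H]2C(C)(C)CCC[C@@]12C | intermediate
25 | methyl (3R)-5-[(1S,4aR,8aR)-2-(acetoxymethyl)-5,5,8a-trimethyl-1,4,4a,5,6,7,8,8a-octahydronaphthalen-1-yl]-3-methylpentanoate | COC(=O)C[C@H](C)CC[C@@H]1C(COC(C)=O)=CC[C@@H]2C(C)(C)CCC[C@@]12C | target

**Step count**
Total step count: 14 (12 in the main line, 2 for the side-chain fragment). Longest linear sequence: 12 steps (steps 1–6 and 9–14).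

**Steps most likely to fail**

Step 10. Hydrogen abstraction may occur at the side-chain allylic C11 or at the C17 methyl instead of ring C7, or the oxidation may stop at the peroxide stage, so that regioisomeric enones form. The fallback places the C7 carbonyl by a regiospecific allylic transposition instead. It sets out from 10 (with 15 as the side-chain source, bypassing steps 6 and 9) and comes back at 19. Ester 15 would be reduced with i-Bu2AlH to (3S)-5-iodo-3-methylpentan-1-ol F1 and silylated (TBSCl, imidazole) to the iodo silyl ether F2. Iodine–lithium exchange with t-BuLi at −78 °C would give the alkyllithium F3, which should add 1,2 to the non-enolisable enone 10 to give the tertiary allylic alcohol F4. Oxidative 1,3-transposition with pyridinium chlorochromate, (C5H5NH)[CrO3Cl], would give the transposed enone silyl ether F5. CrO3/H2SO4 in acetone would remove the silyl group and oxidise the primary alcohol to the keto acid F6, and esterification with TMSCHN2 would give 19.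

Step 5. The tertiary radical may be reduced before it cyclises (net hydrogenation of the 2-propenyl group), the C=N bond may be reduced by the silane, or sulfinate loss may be incomplete. The fallback forms the same C3–C4 bond by carbopalladation. It sets out from 5 and comes back at 10. Alkyne 5 would be iodinated (N-iodosuccinimide, AgNO3 cat.) to the iodoalkyne F7 and reduced with diimide (2-nitrobenzenesulfonyl hydrazide, Et3N) to the (Z)-iodoalkene F8. A 6-exo-trig Heck cyclisation (Pd(OAc)2, PPh3, HCO2Na, DMF, 80 °C) would join C3 to C4, and the neopentyl alkylpalladium, which has no beta-hydrogen, would be captured by formate so that =CH2 becomes the second methyl, giving the ring A diene F9. Hydrogenation of the disubstituted ring A alkene with RhCl(PPh3)3, which spares the trisubstituted enone alkene, would give 10.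

Step 12. The Mitsunobu displacement at the hindered secondary allylic carbinol may fail, or elimination to a ring B diene may take over. The fallback sets C9–H by hydride delivery instead. It sets out from 19 (bypassing step 11) and comes back at 23. 1,4-Hydrosilylation of enone 19 (Et3SiH, RhCl(PPh3)3 cat.) should deliver hydride to C9 anti to the C10 methyl and give the regiodefined triethylsilyl enol ether F10. CsF/PhNTf2 would convert it into the enol triflate F11, and reduction with Pd(OAc)2, PPh3, HCO2H and Bu3N would give 23.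

**Further compounds**
F1 | step 10 | (3S)-5-iodo-3-methylpentan-1-ol | OCC[C@H](C)CCI
F2 | step 10 | tert-butyl{[(3S)-5-iodo-3-methylpentyl]oxy}dimethylsilane | CC(C)(C)[Si](C)(C)OCC[C@H](C)CCI
F3 | step 10 | [(3R)-5-(tert-butyldimethylsilyloxy)-3-methylpentyl]lithium | CC(C)(C)[Si](C)(C)OCC[C@H](C)CC[Li]
F4 | step 10 | (4aR,8aR)-1-[(3R)-5-(tert-butyldimethylsilyloxy)-3-methylpentyl]-2,5,5,8a-tetramethyl-1,4,4a,5,6,7,8,8a-octahydronaphthalen-1-ol (carbinol configuration of no consequence) | CC(C)(C)[Si](C)(C)OCC[C@H](C)CCC1(O)C(C)=CC[C@@H]2C(C)(C)CCC[C@@]12C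
F5 | step 10 | (4aR,8aR)-4-[(3R)-5-(tert-butyldimethylsilyloxy)-3-methylpentyl]-3,4a,8,8-tetramethyl-4a,5,6,7,8,8a-hexahydronaphthalen-2(1H)-one | CC(C)(C)[Si](C)(C)OCC[C@H](C)CCC1=C(C)C(=O)C[C@@H]2C(C)(C)CCC[C@@]12C
F6 | step 10 | (3R)-3-methyl-5-[(4aR,8aR)-2,5,5,8a-tetramethyl-3-oxo-3,4,4a,5,6,7,8,8a-octahydronaphthalen-1-yl]pentanoic acid | OC(=O)C[C@H](C)CCC1=C(C)C(=O)C[C@@H]2C(C)(C)CCC[C@@]12C
F7 | step 5 | (5R,6R)-6-(3-iodoprop-2-yn-1-yl)-2,6-dimethyl-5-(prop-1-en-2-yl)cyclohex-2-en-1-one | O=C1C(C)=CC[C@H](C(C)=C)[C@@]1(C)CC#CI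
F8 | step 5 | (5R,6R)-6-[(2Z)-3-iodoprop-2-en-1-yl]-2,6-dimethyl-5-(prop-1-en-2-yl)cyclohex-2-en-1-one | O=C1C(C)=CC[C@H](C(C)=C)[C@@]1(C)C/C=C\I
F9 | step 5 | (4aR,8aR)-2,5,5,8a-tetramethyl-4a,5,8,8a-tetrahydronaphthalen-1(4H)-one | O=C1C(C)=CC[C@@H]2C(C)(C)C=CC[C@@]12C
F10 | step 12 | methyl (3R)-3-methyl-5-[(1S,4aR,8aR)-2,5,5,8a-tetramethyl-3-(triethylsilyloxy)-1,4,4a,5,6,7,8,8a-octahydronaphthalen-1-yl]pentanoate | COC(=O)C[C@H](C)CC[C@@H]1C(C)=C(O[Si](CC)(CC)CC)C[C@@H]2C(C)(C)CCC[C@@]12C
F11 | step 12 | methyl (3R)-3-methyl-5-[(1S,4aR,8aR)-2,5,5,8a-tetramethyl-3-(trifluoromethanesulfonyloxy)-1,4,4a,5,6,7,8,8a-octahydronaphthalen-1-yl]pentanoate | COC(=O)C[C@H](C)CC[C@@H]1C(C)=C(OS(=O)(=O)C(F)(F)F)C[C@@H]2C(C)(C)CCC[C@@]12C
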